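To the colleague whose hunch was first order in both free catalyst and reagent: that suits the free catalyst, but not the reagent.

left-handed substrate 0.10 M; reagent 0.150 M; free catalyst 1.4 mM; right-handed substrate 0.10 M

    reagent + free catalyst + right-handed substrate → free catalyst + right-handed product (k1 = 82.3 L² mol⁻² s⁻¹)
    free catalyst → spent catalyst (k2 = 0.0128 s⁻¹)
    reagent + free catalyst + left-handed substrate → free catalyst + left-handed product (k3 = 5910 L² mol⁻² s⁻¹)

- free catalyst is single-handed; left-handed substrate and right-handed substrate are mirror images of each other, charged as a racemate, each of them at the stated concentration
- charge of left-handed substrate (flask): 0.10 M

* apparent order in free catalyst when 50% of the left-handed substrate and right-handed substrate together are converted (percent change of the rate of making left-handed product for one percent more free catalyst charged)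
* apparent order in reagent when 50% of the left-handed substrate and right-handed substrate together are converted (percent change of the rate of making left-handed product for one percent more reagent charged)

Both substrates meet the same [free catalyst] and [reagent], so their speeds, each taken per unit of its own concentration, stand in the selectivity factor 71.8, and [left-handed substrate] at a given conversion does not move with either charge. The comparison at 50% total conversion, called the mark here, therefore runs through [reagent] and [free catalyst]. Each turnover uses one reagent, so in this flask:

reagent used at the mark = 0.100 M

reagent left = 0.0500 M

The rule is the reagent leverage, the reagent charged over the reagent left at the mark:

leverage = 3.00

The rate of making left-handed product is the step's constant times [reagent], [free catalyst] and [left-handed substrate]. One percent more charge adds that whole amount to a remainder smaller than the charge, so with [free catalyst] held my reckoning gives an order in reagent of 3.00. More free catalyst shortens the run in proportion and so loses less to decay before the mark at 5.57 s, which gives an order of 1.07.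

The forecast gives 1.07 in free catalyst and 3.17 in reagent: “so I compared rates at fixed conversion rather than fixed time”. Its reagent order is higher than my leverage, which counts no catalyst decay.

The simulation gives 1.1 in free catalyst and 3.2 in reagent.

The flask reaches the mark at 5.57 s with 33.3% of its reagent left, and reagent use by the left-handed path over the right-handed path reads 36 at 0.701 s and 0.16 at 15.0 s. In the flask charged with twice the reagent the leverage is 1.50, and the time to the mark is 0.307 of the first flask's.

(The rate constants were drawn at random within sensible limits; the result is computed.)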